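How far did this flask get in 8.0 min, and with what excess of one hand over the other?

- epsilon: left-handed substrate 0.74 M; right-handed substrate 0.74 M; solid reagent 0.74 M; free catalyst 0.47 mM; impurity 0.28 mM; the very flask that is asked about, followed so far
- flask: left-handed substrate 0.74 M; solid reagent 0.740 M; free catalyst 0.47 mM; impurity 0.28 mM; right-handed substrate 0.74 M; time 8.0 min

- epsilon (time / s: left-handed substrate / %, right-handed substrate / %): 10.0: 48.0, 50.4; 15.0: 46.7, 50.4; 20.0: 46.0, 50.0; 30.0: 42.4, 49.8; 40.0: 40.2, 49.5

(each reading ± 0.3 percentage points)

* part of the left-handed substrate and right-handed substrate charged together that has reacted at 8.0 min
* excess of left-handed product over right-handed product in the product at 8.0 min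
* excess of right-handed substrate over left-handed substrate among what is left of the two at 8.0 min

- free catalyst is single-handed; left-handed substrate and right-handed substrate are mirror images of each other, charged as a racemate, each of them at the stated concentration
- as a solid, counted per litre of solution: solid reagent
- the numbers in the tables scatter by 0.3 percentage points (one standard deviation)
- at the start none of the solid reagent is in solution
- an excess is below zero if the other one leads

1. I froze one thing, the rate of loss. Over the first 40.0 s the two substrates together lost 0.154 /min, counted as a fraction of their joint charge, and the left-handed readings fell nearly in a straight line.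

2. I assumed one solid reagent per substrate. The charge of solid reagent then covered 50.0 % of the substrates, so it was the limiting reagent.

3. First extreme: solid reagent without end. The frozen rate gave 123 % reacted in 8.0 min, more than the charge holds.

4. Second extreme: reaction without delay. That flask stopped at once at 50.0 %.

5. I let the real flask run at the frozen rate towards that stop, as an estimate. I called the time to reach it the reagent lifetime, the cover divided by the frozen rate: 3.24 min.

6. This lifetime was shorter than 8.0 min, so I committed to 50.0 % reacted. Product and remainder then each held half of the racemate, so I expected the two excesses to be equal. I put no number on them.

7. The forecast went further and gave 50 % reacted, 82 % for the product and 81 % for the remainder. Its ground: “That looks zero-order, probably limited by the solid dissolving or by a saturated catalyst.”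

8. The flask gave 50.0 % reacted, 86.8 % for the product and 86.8 % for the remainder.

    free catalyst + left-handed substrate ⇌ catalyst intermediate A (K = 3.70 /M, k = 24400 /M/s)
    free catalyst + right-handed substrate ⇌ catalyst intermediate B (K = 0.280 /M, k = 5280 /M/s)
    partner + catalyst intermediate A → free catalyst + left-handed product (k = 1160 /M/s)
    partner + catalyst intermediate B → free catalyst + right-handed product (k = 383 /M/s)
    solid reagent ⇌ partner, rate k5*(cs5 - [partner]) while solid is left; crystals form when [partner] > cs5 (solubility = 0.0650 M, k = 0.108 /s)
    free catalyst → spent catalyst A (k = 7.14 × 10⁻⁵ /s)
    free catalyst + impurity → spent catalyst B (k = 1.52 × 10⁵ /M/s)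

In this flask the two products together stood at 49.5 % and the solid reagent at 0 % at 4.00 min, later than the lifetime of 3.24 min. The forecast's excess of right-handed substrate came 5.8 percentage points low. For the neighbour flask with 3.0 M of solid reagent, the same reckoning gave a cover of 203 %, above the whole of the substrates, and a lifetime of 13.1 min, longer than 8.0 min. That neighbour flask still held 66.6 % of its solid reagent at 8.00 min. There 63.6 % had reacted, less than the 123 % of the frozen rate, left-handed substrate stood at 0 %, right-handed product stood at 13.6 %, and the excess of left-handed product was 57.3 %.

All runs are simulated for substances that don't exist; the scatter is artificial.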